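C3–C4 hydroacylation route to AChE-IN-17, (2S)-5,7,2',4'-tetrahydroxy-8-prenyl-5'-(1,1-dimethylallyl)flavanone

1. Retrosynthesis: take off four MOM ethers. Cut C3–C4 of ring C (the CH2–C=O bond) as the reverse of a hydroacylation, giving a ring A aldehyde (C4–H) whose ortho oxygen O1 carries the enol ether C2(=C3H2)–ring B. Then cut O1–C2, C8–CH2 (prenyl) and C5'–CMe2 (1,1-dimethylallyl).
2. Enabling feature: C2 bears only O1, ring B and H, C3 is a bare CH2, and C4 sits on ring A ortho to O1. Ring C is therefore an isomer of an aldehyde plus a 1,1-disubstituted enol ether with no allylic hydrogen, linked through C4–C4a–C8a–O1–C2=C3.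
3. Forward: ring A (2,4,6-trihydroxybenzaldehyde) is C-prenylated and bis-protected so that only the OH between CHO and prenyl stays free, which fixes 8-prenyl over 6-prenyl. Ring B (2,4-dihydroxybenzaldehyde) gets its 1,1-dimethylallyl group by aromatic Claisen rearrangement.
4. The two rings are joined at O1–C2 by Mitsunobu etherification of a chlorohydrin. HCl is then lost to give the enol ether, ring C closes last, and the MOM groups come off.
5. Stereochemistry: the only stereocentre, C2 (S), is created in the ring closure by hydride delivery from a rhodium hydride carrying a chiral bisphosphine. The racemic centre made on the way is erased first, and the end game is acidic, never basic, so that C2 does not open to the chalcone.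

Key step: step 10

Assumption: the DTBM-SEGPHOS enantiomer used is the one that gives (2S) on this substrate class; a first run shows the sense of induction. Flavanone numbering (O1, C2, C3, C4, C4a, C5–C8, C8a, ring B primed) is used for all intermediates.

Step 1
Reactants: 1 2,4,6-trihydroxybenzaldehyde
Product: 2 2,4,6-trihydroxy-3-(3-methylbut-2-en-1-yl)benzaldehyde
Conditions: prenyl bromide (1 equiv), KOH, H2O, 0 °C to rt
Reagents that add atoms: prenyl bromide (1-bromo-3-methylbut-2-ene), CC(C)=CCBr
Why: C-alkylation of an acylphloroglucinol phenolate in water steers the soft allylic bromide to carbon, C3 and C5 of 1 are equivalent so only one mono-C-prenyl isomer can form, and limiting the bromide holds back double alkylation.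

Step 2
Reactants: 2 2,4,6-trihydroxy-3-(3-methylbut-2-en-1-yl)benzaldehyde
Product: 3 2-hydroxy-4,6-bis(methoxymethoxy)-3-(3-methylbut-2-en-1-yl)benzaldehyde
Conditions: MOMCl (2.1 equiv), K2CO3, acetone, 0 °C to rt
Reagents that add atoms: chloromethyl methyl ether (MOMCl), COCCl
Why: In this Williamson-type O-alkylation the acidic 4-OH reacts first, and of the two ortho hydroxyls the open 6-OH reacts before the 2-OH, which is wedged between CHO and prenyl and hydrogen-bonded to the carbonyl.

Step 3
Reactants: 4 2,4-dihydroxybenzaldehyde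
Product: 5 2-hydroxy-4-[(3-methylbut-2-en-1-yl)oxy]benzaldehyde
Conditions: prenyl bromide (1.05 equiv), K2CO3 (1 equiv), acetone, rt to reflux
Reagents that add atoms: prenyl bromide (1-bromo-3-methylbut-2-ene), CC(C)=CCBr
Why: Williamson ether synthesis is selective for the more acidic, unchelated 4-OH because the 2-OH is tied up in a hydrogen bond to the aldehyde.

Step 4
Reactants: 5 2-hydroxy-4-[(3-methylbut-2-en-1-yl)oxy]benzaldehyde
Product: 6 2-(methoxymethoxy)-4-[(3-methylbut-2-en-1-yl)oxy]benzaldehyde
Conditions: NaH, MOMCl, DMF, 0 °C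
Reagents that add atoms: chloromethyl methyl ether (MOMCl), COCCl
Why: Full deprotonation breaks the chelate so that O-alkylation proceeds, and capping the 2-OH removes the hydrogen-bond bond fixation that would send the coming rearrangement to C3.

Step 5
Reactants: 6 2-(methoxymethoxy)-4-[(3-methylbut-2-en-1-yl)oxy]benzaldehyde
Product: 8 4-hydroxy-2-(methoxymethoxy)-5-(2-methylbut-3-en-2-yl)benzaldehyde, via ortho-dienone 7 (not isolated)
Conditions: N,N-diethylaniline, 200 °C, sealed tube, argon
Reagents that add atoms: none
Why: The aromatic Claisen rearrangement ([3,3] shift with allyl inversion) turns the O-prenyl group into a C-bound 1,1-dimethylallyl group, goes to C5 because C3 between two alkoxy groups cannot take a tertiary carbon, and dienone 7 tautomerises to the phenol in the basic solvent.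

Step 6
Reactants: 8 4-hydroxy-2-(methoxymethoxy)-5-(2-methylbut-3-en-2-yl)benzaldehyde
Product: 9 2,4-bis(methoxymethoxy)-5-(2-methylbut-3-en-2-yl)benzaldehyde
Conditions: NaH, MOMCl, DMF, 0 °C to rt
Reagents that add atoms: chloromethyl methyl ether (MOMCl), COCCl
Why: O-alkylation of the sodium phenolate with the small, very reactive MOMCl overcomes the crowding by the neighbouring tertiary alkyl group.

Step 7
Reactants: 9 2,4-bis(methoxymethoxy)-5-(2-methylbut-3-en-2-yl)benzaldehyde
Product: 10 rac-2-chloro-1-[2,4-bis(methoxymethoxy)-5-(2-methylbut-3-en-2-yl)phenyl]ethan-1-ol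
Conditions: ICH2Cl, MeLi·LiBr (added slowly to the mixture), THF/Et2O, −78 °C; AcOH quench at −78 °C
Reagents that add atoms: chloroiodomethane, ClCI
Why: Chloromethyllithium, a lithium carbenoid made in situ by iodine–lithium exchange that outruns carbonyl attack by MeLi, adds to the aldehyde, the cold acid quench stops before epoxide closure, and the new carbinol centre is racemic and is erased in step 9.

Step 8
Reactants: 3 2-hydroxy-4,6-bis(methoxymethoxy)-3-(3-methylbut-2-en-1-yl)benzaldehyde, 10 rac-2-chloro-1-[2,4-bis(methoxymethoxy)-5-(2-methylbut-3-en-2-yl)phenyl]ethan-1-ol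
Product: 11 rac-2-{1-[2,4-bis(methoxymethoxy)-5-(2-methylbut-3-en-2-yl)phenyl]-2-chloroethoxy}-4,6-bis(methoxymethoxy)-3-(3-methylbut-2-en-1-yl)benzaldehyde
Conditions: PPh3, DIAD, THF (concentrated), 0 °C to rt
Reagents that add atoms: none
Why: Mitsunobu etherification suits the acidic salicylaldehyde-type phenol, the electron-rich benzylic alkoxyphosphonium ion can react by direct displacement or through an ion pair, and both paths give the same racemic ether whose centre is erased in step 9.

Step 9
Reactants: 11 rac-2-{1-[2,4-bis(methoxymethoxy)-5-(2-methylbut-3-en-2-yl)phenyl]-2-chloroethoxy}-4,6-bis(methoxymethoxy)-3-(3-methylbut-2-en-1-yl)benzaldehyde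
Product: 12 2-({1-[2,4-bis(methoxymethoxy)-5-(2-methylbut-3-en-2-yl)phenyl]ethenyl}oxy)-4,6-bis(methoxymethoxy)-3-(3-methylbut-2-en-1-yl)benzaldehyde
Conditions: KOtBu, THF, 0 °C to rt; chromatography on Et3N-deactivated silica
Reagents that add atoms: none
Why: E2 dehydrochlorination, the standard way from 2-haloethyl aryl ethers to aryl vinyl ethers, removes the benzylic alpha-oxy hydrogen at C2 with chloride as much the better leaving group, and the aldehyde cannot enolise.

Step 10
Reactants: 12 2-({1-[2,4-bis(methoxymethoxy)-5-(2-methylbut-3-en-2-yl)phenyl]ethenyl}oxy)-4,6-bis(methoxymethoxy)-3-(3-methylbut-2-en-1-yl)benzaldehyde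
Product: 13 (2S)-2-[2,4-bis(methoxymethoxy)-5-(2-methylbut-3-en-2-yl)phenyl]-5,7-bis(methoxymethoxy)-8-(3-methylbut-2-en-1-yl)-2,3-dihydro-4H-chromen-4-one
Conditions: [Rh(cod)Cl]2 (2.5 mol %), DTBM-SEGPHOS (5 mol %, enantiomer giving the (2S) product), Na[B(3,5-(CF3)2C6H3)4] (5 mol %), 4 Å sieves, 1,4-dioxane, 60–80 °C
Reagents that add atoms: none
Why: Proposed new method: the cationic bisphosphine complex of monovalent rhodium binds the enol ether C2=C3, adds oxidatively into the aldehyde C4–H bond to give an acyl hydride of trivalent rhodium, passes the hydride to C2 while rhodium takes the unhindered C3, and reductive elimination from the seven-membered acyl alkyl rhodacycle forms C3–C4 and frees the catalyst. The closest known reaction types are the enantioselective rhodium-catalysed intramolecular hydroacylations of ortho-(2-substituted allyl)benzaldehydes to 3-substituted 1-tetralones (same ring size, CH2 where O1 stands here) and of N-(1-substituted vinyl)indole-2-carbaldehydes (a heteroatom on the alkene carbon that takes up hydride), whereas an aryl 1-arylvinyl ether closing to a chroman-4-one has not been shown. Ring C closes 6-endo-trig at the alkene; the 5-exo mode would need a tertiary rhodium alkyl at C2 and a quaternary carbon in a 2-methyl-2-arylbenzofuran-3-one, and since hydride insertion is reversible the faster reductive elimination of the primary alkyl should decide, as it does for 1,1-disubstituted alkenes in the known cases. C2 is the only new stereocentre and is set by the face of C2=C3 that the twofold-symmetric chiral pocket of the ligand offers to the Rh–H bond. Of the three alkenes only C2=C3 can chelate the rhodium held at C4, the prenyl alkene being trisubstituted and the 1,1-dimethylallyl vinyl group neopentylic and remote, and C2=C3 has no allylic hydrogen, so the alkene isomerisation that competes in the all-carbon series is impossible. Decarbonylation is held back by that chelation and by masking the 5-OH (a free phenolate would tie rhodium to the side of C4 away from the alkene), loss of aryloxide from the rhodacycle is hindered because O1 lies inside the ring and cannot align syn-coplanar with Rh–C3, and the non-coordinating anion, sieves and aprotic solvent keep the acid-labile enol ether from hydrolysis.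

Step 11
Reactants: 13 (2S)-2-[2,4-bis(methoxymethoxy)-5-(2-methylbut-3-en-2-yl)phenyl]-5,7-bis(methoxymethoxy)-8-(3-methylbut-2-en-1-yl)-2,3-dihydro-4H-chromen-4-one
Product: 14 AChE-IN-17, (2S)-2-[2,4-dihydroxy-5-(2-methylbut-3-en-2-yl)phenyl]-5,7-dihydroxy-8-(3-methylbut-2-en-1-yl)-2,3-dihydro-4H-chromen-4-one
Conditions: conc. aq HCl (cat.), MeOH, rt to 40 °C, short contact time, neutral work-up
Reagents that add atoms: none
Why: Acid-catalysed transacetalisation of phenolic MOM ethers to methanol is the usual last step for prenylated flavanones, and it avoids the phenolate-driven ring opening to the chalcone that would racemise C2 or move the prenyl group to C6.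

Compound list
1 | 2,4,6-trihydroxybenzaldehyde | O=Cc1c(O)cc(O)cc1O | starting material
2 | 2,4,6-trihydroxy-3-(3-methylbut-2-en-1-yl)benzaldehyde | CC(C)=CCc1c(O)cc(O)c(C=O)c1O | intermediate
3 | 2-hydroxy-4,6-bis(methoxymethoxy)-3-(3-methylbut-2-en-1-yl)benzaldehyde | CC(C)=CCc1c(OCOC)cc(OCOC)c(C=O)c1O | intermediate
4 | 2,4-dihydroxybenzaldehyde | O=Cc1ccc(O)cc1O | starting material
5 | 2-hydroxy-4-[(3-methylbut-2-en-1-yl)oxy]benzaldehyde | CC(C)=CCOc1ccc(C=O)c(O)c1 | intermediate
6 | 2-(methoxymethoxy)-4-[(3-methylbut-2-en-1-yl)oxy]benzaldehyde | CC(C)=CCOc1ccc(C=O)c(OCOC)c1 | intermediate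
7 | ortho-dienone, 6-(methoxymethoxy)-3-(2-methylbut-3-en-2-yl)-4-oxocyclohexa-1,5-diene-1-carbaldehyde (racemic, not isolated) | O=CC1=CC(C(C)(C)C=C)C(=O)C=C1OCOC | intermediate
8 | 4-hydroxy-2-(methoxymethoxy)-5-(2-methylbut-3-en-2-yl)benzaldehyde | C=CC(C)(C)c1cc(C=O)c(OCOC)cc1O | intermediate
9 | 2,4-bis(methoxymethoxy)-5-(2-methylbut-3-en-2-yl)benzaldehyde | C=CC(C)(C)c1cc(C=O)c(OCOC)cc1OCOC | intermediate
10 | rac-2-chloro-1-[2,4-bis(methoxymethoxy)-5-(2-methylbut-3-en-2-yl)phenyl]ethan-1-ol | C=CC(C)(C)c1cc(C(O)CCl)c(OCOC)cc1OCOC | intermediate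
11 | rac-2-{1-[2,4-bis(methoxymethoxy)-5-(2-methylbut-3-en-2-yl)phenyl]-2-chloroethoxy}-4,6-bis(methoxymethoxy)-3-(3-methylbut-2-en-1-yl)benzaldehyde | C=CC(C)(C)c1cc(C(CCl)Oc2c(C=O)c(OCOC)cc(OCOC)c2CC=C(C)C)c(OCOC)cc1OCOC | intermediate
12 | 2-({1-[2,4-bis(methoxymethoxy)-5-(2-methylbut-3-en-2-yl)phenyl]ethenyl}oxy)-4,6-bis(methoxymethoxy)-3-(3-methylbut-2-en-1-yl)benzaldehyde | C=CC(C)(C)c1cc(C(=C)Oc2c(C=O)c(OCOC)cc(OCOC)c2CC=C(C)C)c(OCOC)cc1OCOC | intermediate
13 | (2S)-2-[2,4-bis(methoxymethoxy)-5-(2-methylbut-3-en-2-yl)phenyl]-5,7-bis(methoxymethoxy)-8-(3-methylbut-2-en-1-yl)-2,3-dihydro-4H-chromen-4-one | C=CC(C)(C)c1cc([C@@H]2CC(=O)c3c(OCOC)cc(OCOC)c(CC=C(C)C)c3O2)c(OCOC)cc1OCOC | intermediate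
14 | AChE-IN-17, (2S)-2-[2,4-dihydroxy-5-(2-methylbut-3-en-2-yl)phenyl]-5,7-dihydroxy-8-(3-methylbut-2-en-1-yl)-2,3-dihydro-4H-chromen-4-one | C=CC(C)(C)c1cc([C@@H]2CC(=O)c3c(O)cc(O)c(CC=C(C)C)c3O2)c(O)cc1O | target

Total step count: 11. Longest linear sequence: 9 steps (4 to 14, steps 3 to 11).

Steps most likely to fail

Step 10 (the labelled step).
- What may go wrong: decarbonylation of the acyl rhodium hydride, hydride delivery with the opposite regiochemistry, loss of the aryloxide from the rhodacycle, acid-triggered cleavage of the enol ether, or poor facial selectivity.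
- Fallback: it uses known chemistry, sets out from chloro ether 11 and comes back at 13.
  - Compound 11 is closed by the known carbene-catalysed intramolecular nucleophilic acylation of an alkyl halide. Conditions are 3-benzyl-5-(2-hydroxyethyl)-4-methylthiazolium chloride (20 mol %), Cs2CO3, NaI (cat.), dioxane, 80–100 °C.
  - The aldehyde becomes an acyl anion equivalent that displaces chloride at C3 (6-exo-tet) and gives the racemic tetra-MOM flavanone F1.
  - F1 is then resolved by the known kinetic resolution of racemic flavanones through asymmetric transfer hydrogenation. Conditions are RuCl[(R,R)-TsDPEN](p-cymene), HCO2H/Et3N, EtOAc, rt, run to just past half conversion.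
  - The (2R) ketone is expected to be reduced faster, to the cis (2R,4R)-flavan-4-ol F2, which is separated by chromatography. The unreacted (2S) ketone is 13.

Step 8.
- What may go wrong: slow attack of the doubly ortho-substituted, hydrogen-bonded phenol on the crowded alkoxyphosphonium ion. Ionisation is then followed by proton loss or capture of the hydrazide instead of ether formation.
- Fallback: it sets out from 9 (with 3) and comes back at 11.
  - Corey–Chaykovsky methylenation of 9 (Me3SI, NaH, DMSO/THF, 0 °C) gives the aryl oxirane F3.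
  - Phenol 3 opens F3 under mild Lewis acid activation (LiClO4, MeCN, rt to 40 °C). Ring strain and the 2,4-dioxygenated ring B direct attack to the benzylic carbon, giving the primary alcohol F4.
  - Appel chlorination (PPh3, CCl4, CH2Cl2, 0 °C to rt) returns 11.

Step 5.
- What may go wrong: migration to C3 instead of C5, further rearrangement of the first-formed phenol along the abnormal Claisen pathway, or thermal loss of the prenyl group.
- Fallback: it has no sigmatropic step, sets out from 4 and comes back at 9.
  - Electrophilic bromination of 4 (NBS, MeCN, 0 °C) goes para to the 2-OH and ortho to the 4-OH and gives 5-bromo-2,4-dihydroxybenzaldehyde F5.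
  - NaH and MOMCl in DMF give 5-bromo-2,4-bis(methoxymethoxy)benzaldehyde F6.
  - A branched-selective (gamma-selective) Suzuki–Miyaura allyl–aryl coupling with prenylboronic acid pinacol ester (CC(C)=CCB1OC(C)(C)C(C)(C)O1) forms the aryl–CMe2 bond and gives 9. Conditions are Pd(OAc)2, a biaryl dialkylphosphine of the ligand class known to give the branched isomer, aq K3PO4, THF, 40 °C.

Further compounds
F1 | step 10 | racemic 2-[2,4-bis(methoxymethoxy)-5-(2-methylbut-3-en-2-yl)phenyl]-5,7-bis(methoxymethoxy)-8-(3-methylbut-2-en-1-yl)-2,3-dihydro-4H-chromen-4-one | C=CC(C)(C)c1cc(C2CC(=O)c3c(OCOC)cc(OCOC)c(CC=C(C)C)c3O2)c(OCOC)cc1OCOC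
F2 | step 10 | (2R,4R)-2-[2,4-bis(methoxymethoxy)-5-(2-methylbut-3-en-2-yl)phenyl]-5,7-bis(methoxymethoxy)-8-(3-methylbut-2-en-1-yl)-3,4-dihydro-2H-chromen-4-ol | C=CC(C)(C)c1cc([C@H]2C[C@@H](O)c3c(OCOC)cc(OCOC)c(CC=C(C)C)c3O2)c(OCOC)cc1OCOC
F3 | step 8 | rac-2-[2,4-bis(methoxymethoxy)-5-(2-methylbut-3-en-2-yl)phenyl]oxirane | C=CC(C)(C)c1cc(C2CO2)c(OCOC)cc1OCOC
F4 | step 8 | rac-2-{1-[2,4-bis(methoxymethoxy)-5-(2-methylbut-3-en-2-yl)phenyl]-2-hydroxyethoxy}-4,6-bis(methoxymethoxy)-3-(3-methylbut-2-en-1-yl)benzaldehyde | C=CC(C)(C)c1cc(C(CO)Oc2c(C=O)c(OCOC)cc(OCOC)c2CC=C(C)C)c(OCOC)cc1OCOC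
F5 | step 5 | 5-bromo-2,4-dihydroxybenzaldehyde | O=Cc1cc(Br)c(O)cc1O
F6 | step 5 | 5-bromo-2,4-bis(methoxymethoxy)benzaldehyde | O=Cc1cc(Br)c(OCOC)cc1OCOC
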